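**Plan** (ring A = acetylated arene, ring B = its pyran, ring C = dimethoxy arene, ring D = its pyran, C* = the stereocentre)
1. Cuts, last bond first: ring D back to a free ring-C phenol and 3-methylbut-2-enal; the two C–H bonds of C*H–CH3 back to C*=CH2; C4=C3 and C*=CH2 together back to a styrene and an aryl alkyne; then C*–aryl, O1–C2 and C4a–vinyl.
2. Enabling feature: C3 of ring B carries both the ring alkene C3=C4 and the exocyclic carbon C*, so ring B with a methylidene on C* is a 1-vinylcycloalkene, the enyne-metathesis product of a C4a vinyl group and an alkyne C3≡C*–aryl held on O1 through C2Me2.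
3. Forward: ring A receives iodide, vinyl and the tertiary propargyl ether; the ring-C aryl iodide is coupled to the alkyne; ring B closes (step 7); C*=CH2 is reduced; ring D is annulated last.
4. Stereochemistry: the only centre, C* (S), comes from catalyst-controlled hydrogenation of C*=CH2 (step 8), run before ring D exists so that no cis-disubstituted chromene alkene competes for the catalyst.

Key step: step 7

Assumption: the sense of induction of the phosphine-oxazoline ligand on this diene cannot be predicted with confidence, so the tBu-PHOX antipode that gives (S) at C* is to be fixed in a small-scale trial.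

Step 1
Reactants: 1 1-(2,4-dihydroxy-6-methoxyphenyl)ethanone
Product: 2 1-(2,4-dihydroxy-3-iodo-6-methoxyphenyl)ethanone
Conditions: BnNMe3·ICl2 (1.0 equiv), NaHCO3, CH2Cl2/MeOH, 0 °C to rt
Reagents that add atoms: benzyltrimethylammonium dichloroiodate, C[N+](C)(C)Cc1ccccc1.Cl[I-]Cl
Why: Electrophilic aromatic iodination with the dichloroiodate should occur at C3, the ring carbon ortho to both free hydroxyl groups and para to the methoxy group, which is the most activated and least hindered position, one equivalent of reagent limiting a second iodination at C5.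

Step 2
Reactants: 2 1-(2,4-dihydroxy-3-iodo-6-methoxyphenyl)ethanone
Product: 3 1-(3-ethenyl-2,4-dihydroxy-6-methoxyphenyl)ethanone
Conditions: vinyl-Bpin (1.3 equiv), PdCl2(dppf) (3 mol%), K2CO3 (3 equiv), 1,4-dioxane/H2O 4:1, 80 °C
Reagents that add atoms: 2-ethenyl-4,4,5,5-tetramethyl-1,3,2-dioxaborolane, C=CB1OC(C)(C)C(C)(C)O1
Why: Suzuki–Miyaura coupling of the aryl iodide with a vinylboronate is a standard vinylation that runs on the free phenoxides in aqueous carbonate and does not touch the ketone.

Step 3
Reactants: 3 1-(3-ethenyl-2,4-dihydroxy-6-methoxyphenyl)ethanone; 4 3-chloro-3-methylbut-1-yne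
Product: 5 1-[3-ethenyl-2-hydroxy-6-methoxy-4-(2-methylbut-3-yn-2-yloxy)phenyl]ethanone
Conditions: 4 (1.3 equiv), CuCl2·2H2O (1 mol%), DBU (1.3 equiv), MeCN, 0 °C
Reagents that add atoms: none
Why: Copper-catalysed propargylic substitution through a copper acetylide (allenylidene) should etherify only the more acidic free 4-OH, because the 2-OH is locked in a hydrogen bond to the acetyl group, and the low temperature keeps the aryl propargyl ether from rearranging.

Step 4
Reactants: 6 4-bromo-3,5-dimethoxyphenol
Product: 7 (4-bromo-3,5-dimethoxyphenoxy)(tert-butyl)dimethylsilane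
Conditions: TBSCl (1.2 equiv), imidazole (2 equiv), DMF, rt
Reagents that add atoms: tert-butyldimethylsilyl chloride, CC(C)(C)[Si](C)(C)Cl
Why: Silylation of a phenol with TBSCl and imidazole is standard and masks the ring-C oxygen through the organometallic, metathesis and hydrogenation steps.

Step 5
Reactants: 7 (4-bromo-3,5-dimethoxyphenoxy)(tert-butyl)dimethylsilane
Product: 9 tert-butyl(4-iodo-3,5-dimethoxyphenoxy)dimethylsilane, via aryllithium 8 (not isolated)
Conditions: n-BuLi (1.05 equiv), THF, −78 °C; then I2 (1.1 equiv), −78 °C to rt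
Reagents that add atoms: iodine, II; n-butyllithium, [Li]CCCC (its lithium stays only in intermediate 8)
Why: Bromine–lithium exchange at −78 °C gives an aryllithium held between two methoxy groups that is quenched by iodine, exchanging the sluggish bromide for an iodide that can be coupled at low temperature.

Step 6
Reactants: 5 1-[3-ethenyl-2-hydroxy-6-methoxy-4-(2-methylbut-3-yn-2-yloxy)phenyl]ethanone; 9 tert-butyl(4-iodo-3,5-dimethoxyphenoxy)dimethylsilane
Product: 10 1-[4-({4-[4-(tert-butyldimethylsilyloxy)-2,6-dimethoxyphenyl]-2-methylbut-3-yn-2-yl}oxy)-3-ethenyl-2-hydroxy-6-methoxyphenyl]ethanone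
Conditions: PdCl2(PPh3)2 (5 mol%), CuI (10 mol%), Et3N/THF 1:1, degassed, 40 °C
Reagents that add atoms: none
Why: Sonogashira coupling of a terminal alkyne with an aryl iodide proceeds near room temperature even with two ortho methoxy groups, which keeps the aryl propargyl ether below the temperature of its Claisen rearrangement and leaves the styrene, the ketone and the hydrogen-bonded phenol as spectators.

Step 7
Reactants: 10 1-[4-({4-[4-(tert-butyldimethylsilyloxy)-2,6-dimethoxyphenyl]-2-methylbut-3-yn-2-yl}oxy)-3-ethenyl-2-hydroxy-6-methoxyphenyl]ethanone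
Product: 11 1-[3-{1-[4-(tert-butyldimethylsilyloxy)-2,6-dimethoxyphenyl]ethenyl}-5-hydroxy-7-methoxy-2,2-dimethyl-2H-chromen-6-yl]ethanone
Conditions: second-generation Hoveyda–Grubbs catalyst RuCl2(SIMes)(=CH-C6H4-2-O-i-Pr) (10 mol%), ethylene (1 atm), toluene (0.01 M), 60 °C
Reagents that add atoms: ethylene, C=C (methylidene shuttle: the =CH2 on C* can come from it while the styrene CH2 leaves as ethylene; net an isomerisation)
Why: The catalyst loads as a ruthenium benzylidene on the C4a vinyl group (giving up ethylene), this carbene adds across the tethered alkyne to a ruthenacyclobutene whose opening forms C4=C3 and leaves a new carbene on C*, and methylidene exchange with ethylene then frees C*=CH2 and returns Ru=CH2 to the cycle (should Ru=CH2 add to the alkyne first, the resulting triene closes to the same diene). The closest known reaction type is ring-closing enyne metathesis of ortho-vinylaryl propargyl ethers to 3-vinyl-2H-chromenes. Ring B closes in the exo mode, only C3 of the alkyne entering the six-membered ring, helped by the gem-dimethyl group on C2, whereas the endo mode would need a seven-membered benzoxepine and a bond from C4 to the aryl-bearing carbon. No stereocentre is formed. The selectivity needed is initiation at the styrene and reaction at no other π bond, which the substrate secures because the vinyl group is its only alkene and the 1,1-disubstituted and trisubstituted alkenes of the product are too hindered for further metathesis, while the hydrogen-bonded phenol, the ketone and the silyl ether are tolerated by the catalyst.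

Step 8
Reactants: 11 1-[3-{1-[4-(tert-butyldimethylsilyloxy)-2,6-dimethoxyphenyl]ethenyl}-5-hydroxy-7-methoxy-2,2-dimethyl-2H-chromen-6-yl]ethanone
Product: 12 1-[3-{(1S)-1-[4-(tert-butyldimethylsilyloxy)-2,6-dimethoxyphenyl]ethyl}-5-hydroxy-7-methoxy-2,2-dimethyl-2H-chromen-6-yl]ethanone
Conditions: [Ir(cod)(tBu-PHOX)][B(3,5-(CF3)2C6H3)4] (2 mol%, monovalent iridium, the ligand antipode that furnishes (S) at C*), H2 (1 bar), CH2Cl2, 0 °C
Reagents that add atoms: none
Why: Proposed new method: an iridium dihydride carrying the chiral P,N ligand should bind the least substituted alkene, C*=CH2, and pass both hydrogens to one enantiotopic face, the face being chosen by the contrast between the twisted 2,6-dimethoxyaryl group and the flatter chromen-3-yl group in the ligand pocket, while at 1 bar and 0 °C the trisubstituted C3=C4 alkene next to the gem-dimethyl carbon should stay untouched; the closest known reaction type is iridium phosphine-oxazoline asymmetric hydrogenation of unfunctionalised 1,1-disubstituted alkenes such as 1,1-diarylethenes and α-alkylstyrenes, which has not been shown for the terminal alkene of a 2-aryl-1,3-diene.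

Step 9
Reactants: 12 1-[3-{(1S)-1-[4-(tert-butyldimethylsilyloxy)-2,6-dimethoxyphenyl]ethyl}-5-hydroxy-7-methoxy-2,2-dimethyl-2H-chromen-6-yl]ethanone
Product: 13 1-{5-hydroxy-3-[(1S)-1-(4-hydroxy-2,6-dimethoxyphenyl)ethyl]-7-methoxy-2,2-dimethyl-2H-chromen-6-yl}ethanone
Conditions: Bu4NF/AcOH 1:1 (1.5 equiv), THF, 0 °C to rt
Reagents that add atoms: none
Why: Fluoride cleaves the aryl silyl ether by attack at silicon while acetic acid buffers the phenoxide, conditions under which the ketone, the chromene and the non-acidic C* centre are unaffected.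

Step 10
Reactants: 13 1-{5-hydroxy-3-[(1S)-1-(4-hydroxy-2,6-dimethoxyphenyl)ethyl]-7-methoxy-2,2-dimethyl-2H-chromen-6-yl}ethanone; 14 3-methylbut-2-enal
Product: 16 1-{3-[(1S)-1-(5,7-dimethoxy-2,2-dimethyl-2H-chromen-6-yl)ethyl]-5-hydroxy-7-methoxy-2,2-dimethyl-2H-chromen-6-yl}ethanone (CNP0303487.1), via ortho-quinone methide 15 (not isolated)
Conditions: 14 (2 equiv), ethylenediammonium diacetate (20 mol%), toluene, 110 °C
Reagents that add atoms: none
Why: Amine-catalysed condensation of the ring-C phenol at its free ortho carbon with the enal (Knoevenagel type) gives an ortho-quinone methide that closes ring D by oxa-6π electrocyclisation, the two ortho positions of ring C being equivalent and the ring-A phenol being hydrogen-bonded and blocked at both ortho positions, so that only one chromene can form and C* is not touched.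

**Compound list**
1 | 1-(2,4-dihydroxy-6-methoxyphenyl)ethanone | CC(=O)c1c(O)cc(O)cc1OC | starting material
2 | 1-(2,4-dihydroxy-3-iodo-6-methoxyphenyl)ethanone | CC(=O)c1c(O)c(I)c(O)cc1OC | intermediate
3 | 1-(3-ethenyl-2,4-dihydroxy-6-methoxyphenyl)ethanone | CC(=O)c1c(O)c(C=C)c(O)cc1OC | intermediate
4 | 3-chloro-3-methylbut-1-yne | CC(C)(Cl)C#C | starting material
5 | 1-[3-ethenyl-2-hydroxy-6-methoxy-4-(2-methylbut-3-yn-2-yloxy)phenyl]ethanone | CC(=O)c1c(O)c(C=C)c(OC(C)(C)C#C)cc1OC | intermediate
6 | 4-bromo-3,5-dimethoxyphenol | COc1cc(O)cc(OC)c1Br | starting material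
7 | (4-bromo-3,5-dimethoxyphenoxy)(tert-butyl)dimethylsilane | COc1cc(O[Si](C)(C)C(C)(C)C)cc(OC)c1Br | intermediate
8 | [4-(tert-butyldimethylsilyloxy)-2,6-dimethoxyphenyl]lithium | [Li]c1c(OC)cc(O[Si](C)(C)C(C)(C)C)cc1OC | intermediate
9 | tert-butyl(4-iodo-3,5-dimethoxyphenoxy)dimethylsilane | COc1cc(O[Si](C)(C)C(C)(C)C)cc(OC)c1I | intermediate
10 | 1-[4-({4-[4-(tert-butyldimethylsilyloxy)-2,6-dimethoxyphenyl]-2-methylbut-3-yn-2-yl}oxy)-3-ethenyl-2-hydroxy-6-methoxyphenyl]ethanone (enyne) | CC(=O)c1c(O)c(C=C)c(OC(C)(C)C#Cc2c(OC)cc(O[Si](C)(C)C(C)(C)C)cc2OC)cc1OC | intermediate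
11 | 1-[3-{1-[4-(tert-butyldimethylsilyloxy)-2,6-dimethoxyphenyl]ethenyl}-5-hydroxy-7-methoxy-2,2-dimethyl-2H-chromen-6-yl]ethanone (diene) | CC(=O)c1c(O)c2C=C(C(=C)c3c(OC)cc(O[Si](C)(C)C(C)(C)C)cc3OC)C(C)(C)Oc2cc1OC | intermediate
12 | 1-[3-{(1S)-1-[4-(tert-butyldimethylsilyloxy)-2,6-dimethoxyphenyl]ethyl}-5-hydroxy-7-methoxy-2,2-dimethyl-2H-chromen-6-yl]ethanone | CC(=O)c1c(O)c2C=C([C@H](C)c3c(OC)cc(O[Si](C)(C)C(C)(C)C)cc3OC)C(C)(C)Oc2cc1OC | intermediate
13 | 1-{5-hydroxy-3-[(1S)-1-(4-hydroxy-2,6-dimethoxyphenyl)ethyl]-7-methoxy-2,2-dimethyl-2H-chromen-6-yl}ethanone | CC(=O)c1c(O)c2C=C([C@H](C)c3c(OC)cc(O)cc3OC)C(C)(C)Oc2cc1OC | intermediate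
14 | 3-methylbut-2-enal | CC(C)=CC=O | starting material
15 | 1-{5-hydroxy-3-[(1S)-1-[2,6-dimethoxy-3-(3-methylbut-2-en-1-ylidene)-4-oxocyclohexa-1,5-dien-1-yl]ethyl]-7-methoxy-2,2-dimethyl-2H-chromen-6-yl}ethanone (ortho-quinone methide) | CC(=O)c1c(O)c2C=C([C@H](C)C3=C(OC)C(=CC=C(C)C)C(=O)C=C3OC)C(C)(C)Oc2cc1OC | intermediate
16 | 1-{3-[(1S)-1-(5,7-dimethoxy-2,2-dimethyl-2H-chromen-6-yl)ethyl]-5-hydroxy-7-methoxy-2,2-dimethyl-2H-chromen-6-yl}ethanone | COc1cc2c(c(O)c1C(C)=O)C=C([C@H](C)c1c(OC)cc3c(c1OC)C=CC(C)(C)O3)C(C)(C)O2 | target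

**Step count**
Total: 10 steps. Longest linear sequence: 8 steps (1 → 2 → 3 → 5 → 10 → 11 → 12 → 13 → 16).

**Steps most likely to fail**

Step 8. Hydrogen may be delivered with poor facial selectivity, or may add across the diene in the 1,4 sense or to C3=C4 as well. The fallback separates reduction from stereocontrol and uses only known chemistry. It sets out from 11, which is hydrogenated with RhCl(PPh3)3 (monovalent rhodium) under H2 (1 atm) in benzene/ethanol at rt. This catalyst reduces 1,1-disubstituted alkenes and leaves hindered trisubstituted ones, and it should give racemic silyl ether F1. The enantiomers are then separated by preparative HPLC on a cellulose tris(3,5-dimethylphenylcarbamate) phase, and the (S)-enantiomer is 12, where the route resumes.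

Step 7. The ruthenium benzylidene may fail to add across the alkyne, which is shielded by the 2,6-dimethoxyaryl group, or the catalyst may come to rest as a chelated or hindered disubstituted carbene so that turnover stops. The fallback opens the alkyne with the smallest carbene first and then closes ring B by alkene–alkene metathesis. It sets out from 10, which is treated with second-generation Grubbs catalyst RuCl2(SIMes)(PCy3)(=CHPh) under ethylene (about 4 atm) in CH2Cl2 at 40 °C. Alkyne–ethylene cross-metathesis through Ru=CH2 should give triene F2, a 2,3-disubstituted buta-1,3-diene. F2 is isolated and then submitted to ring-closing metathesis between the styrene and the methylidene on C3 (RuCl2(SIMes)(=CH-C6H4-2-O-i-Pr), toluene, 60 °C, argon sparge to remove ethylene). The six-membered ring is preferred over the seven-membered alternative, and the sequence comes back to the route at 11.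

Step 10. The condensation may stall at the hindered ortho carbon of ring C, or be outrun by self-condensation of the enal or by reversible attack at C8 of ring A. The fallback builds ring D by rearrangement instead of condensation. It sets out from 13, which is etherified with 4 at the free ring-C phenol under the conditions of step 3 (CuCl2·2H2O, DBU, MeCN, 0 °C) to give aryl propargyl ether F3. Heating F3 in xylene at 135 °C should trigger an aromatic propargyl Claisen rearrangement to ortho-allenylphenol F4. A 1,5-hydrogen shift then gives dienone 15, and electrocyclisation returns the route at 16.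

**Further compounds**
F1 | step 8 | racemic 1-[3-{1-[4-(tert-butyldimethylsilyloxy)-2,6-dimethoxyphenyl]ethyl}-5-hydroxy-7-methoxy-2,2-dimethyl-2H-chromen-6-yl]ethanone | CC(=O)c1c(O)c2C=C(C(C)c3c(OC)cc(O[Si](C)(C)C(C)(C)C)cc3OC)C(C)(C)Oc2cc1OC
F2 | step 7 | 1-[4-({4-[4-(tert-butyldimethylsilyloxy)-2,6-dimethoxyphenyl]-2-methyl-3-methylidenepent-4-en-2-yl}oxy)-3-ethenyl-2-hydroxy-6-methoxyphenyl]ethanone | CC(=O)c1c(O)c(C=C)c(OC(C)(C)C(=C)C(=C)c2c(OC)cc(O[Si](C)(C)C(C)(C)C)cc2OC)cc1OC
F3 | step 10 | 1-{3-[(1S)-1-[2,6-dimethoxy-4-(2-methylbut-3-yn-2-yloxy)phenyl]ethyl]-5-hydroxy-7-methoxy-2,2-dimethyl-2H-chromen-6-yl}ethanone | CC(=O)c1c(O)c2C=C([C@H](C)c3c(OC)cc(OC(C)(C)C#C)cc3OC)C(C)(C)Oc2cc1OC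
F4 | step 10 | 1-{5-hydroxy-3-[(1S)-1-[4-hydroxy-2,6-dimethoxy-3-(3-methylbuta-1,2-dien-1-yl)phenyl]ethyl]-7-methoxy-2,2-dimethyl-2H-chromen-6-yl}ethanone | CC(=O)c1c(O)c2C=C([C@H](C)c3c(OC)cc(O)c(C=C=C(C)C)c3OC)C(C)(C)Oc2cc1OC
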